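Monadoxanthin is cut at C11=C12 and C11'=C12' into a C15 acetylenic phosphonium salt, the C10 dialdehyde and a C15 ε-end aldehyde. Everything rests on the acetylenic ring: its tetrasubstituted C5=C6 bond, flanked by the quaternary C1 and carrying the C7≡C8 alkyne on C6, is read as the enol double bond of a Diels–Alder adduct. A catalytic enantioselective [4+2] cycloaddition of an acyclic 2-silyloxydiene (C4=C5–C6=C1, from isopropyl isopropenyl ketone) with methyl vinyl ketone (C2=C3) forms C1–C2 and C3–C4, the quaternary C1 and the C3 stereocentre in one operation. The enol ether then becomes the triflate for Sonogashira coupling, and the acetyl group becomes the C3 oxygen.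

Key step: step 3

Assumption: (R)-α-ionone is taken as purchasable as the single enantiomer; atoms are numbered as in carotenoid nomenclature (acetylenic ring C1–C6, chain C7–C15, primed numbers for the ε half).

Step 1
Reactants: 1 N-methoxy-N-methyl-2-methylpropanamide; 2 isopropenylmagnesium bromide
Product: 4 2,4-dimethylpent-1-en-3-one, via magnesium hemiaminal chelate 3 (not isolated)
Conditions: THF, 0 °C → rt; cold 1 M HCl
Reagents that add atoms: none
Why: Grignard acylation of an N-methoxy-N-methylamide should stop at the chelated tetrahedral adduct, so the enone is released only on acidic work-up and is not attacked a second time.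

Step 2
Reactants: 4 2,4-dimethylpent-1-en-3-one
Product: 5 [(2,4-dimethylpenta-1,3-dien-3-yl)oxy]tri(propan-2-yl)silane
Conditions: i-Pr3SiOTf, Et3N, CH2Cl2, 0 °C → rt
Reagents that add atoms: triisopropylsilyl trifluoromethanesulfonate, CC(C)[Si](C(C)C)(C(C)C)OS(=O)(=O)C(F)(F)F
Why: Soft enolisation with O-silylation can only engage the isopropyl methine, so a single cross-conjugated silyl dienol ether should result, free of geometric isomers because C1 carries two methyl groups.

Step 3
Reactants: 5 [(2,4-dimethylpenta-1,3-dien-3-yl)oxy]tri(propan-2-yl)silane; 6 but-3-en-2-one (methyl vinyl ketone)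
Product: 7 1-[(1R)-3,5,5-trimethyl-4-{[tri(propan-2-yl)silyl]oxy}cyclohex-3-en-1-yl]ethan-1-one
Conditions: (R)-tetrahydro-1-(2-methylphenyl)-3,3-diphenyl-1H,3H-pyrrolo[1,2-c][1,3,2]oxazaborole (20 mol %), Tf2NH (16 mol %), CH2Cl2, −78 → −40 °C
Reagents that add atoms: none
Why: The Tf2NH-activated oxazaborolidine binds the carbonyl oxygen of 6 and lowers its LUMO, and the diene should add in a concerted but asynchronous normal-demand [4+2] transition state in which the silyl enol ether carbon C1 bonds to the CH2 terminus C2 ahead of C4–C3. The closest known reaction type is the cationic-oxazaborolidine-catalysed enantioselective Diels–Alder reaction of 2-(triisopropylsilyloxy)buta-1,3-dienes with acrylate and enone dienophiles. The cyclohexene ring is closed by an intermolecular suprafacial [4+2] cycloaddition (should the process become stepwise, the second bond closes in a 6-(enolexo)-endo-trig conjugate mode), and the new double bond appears at C5=C6 as the tetrasubstituted silyl enol ether. C3 is the only new stereocentre and is set by the catalyst: by the usual model for ketone and ester dienophiles the aryl groups of the (R)-configured catalyst screen the si face of the α-carbon of the bound enone, so C4 should add to the re face and give (R) at C3, independent of endo or exo approach. The step needs "para" regioselectivity (C6–O opposite C3–acyl), which the 2-silyloxy group secures by making C1 the most nucleophilic terminus against the weaker directing effects of the methyl groups; it also needs cycloaddition to outrun desilylation and open-chain conjugate addition, for which the bulky i-Pr3Si group and the low temperature are chosen.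

Step 4
Reactants: 7 1-[(1R)-3,5,5-trimethyl-4-{[tri(propan-2-yl)silyl]oxy}cyclohex-3-en-1-yl]ethan-1-one
Product: 9 (4R)-4-acetyl-2,6,6-trimethylcyclohex-1-en-1-yl trifluoromethanesulfonate, via cesium enolate 8 (not isolated)
Conditions: CsF, PhNTf2, DME, rt
Reagents that add atoms: N-phenylbis(trifluoromethanesulfonimide), O=S(=O)(N(c1ccccc1)S(=O)(=O)C(F)(F)F)C(F)(F)F
Why: Fluoride should remove the silyl group and the liberated enolate, fixed at C5=C6 because C1 is quaternary, should be O-triflated at once by the triflimide present in excess (silyl enol ether to enol triflate exchange).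

Step 5
Reactants: 9 (4R)-4-acetyl-2,6,6-trimethylcyclohex-1-en-1-yl trifluoromethanesulfonate
Product: 10 (1R)-3,5,5-trimethyl-4-{[(trifluoromethyl)sulfonyl]oxy}cyclohex-3-en-1-yl acetate
Conditions: mCPBA, NaHCO3, CH2Cl2, rt
Reagents that add atoms: 3-chloroperbenzoic acid, OOC(=O)c1cccc(Cl)c1
Why: Baeyer–Villiger oxidation of the methyl ketone should proceed with migration of the secondary ring carbon C3 and retention of configuration, while the enol triflate double bond is deactivated towards the peracid by the triflyloxy group.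

Step 6
Reactants: 10 (1R)-3,5,5-trimethyl-4-{[(trifluoromethyl)sulfonyl]oxy}cyclohex-3-en-1-yl acetate; 11 (2E)-3-methylpent-2-en-4-yn-1-ol
Product: 12 (1R)-4-[(3E)-5-hydroxy-3-methylpent-3-en-1-yn-1-yl]-3,5,5-trimethylcyclohex-3-en-1-yl acetate
Conditions: Pd(PPh3)4 (5 mol %), CuI (10 mol %), i-Pr2NH, DMF, 50 °C
Reagents that add atoms: none
Why: Sonogashira coupling of the cyclohexenyl triflate with the terminal alkyne should form the C6–C7 bond and carry the 9E geometry of 11 into the product unchanged.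

Step 7
Reactants: 12 (1R)-4-[(3E)-5-hydroxy-3-methylpent-3-en-1-yn-1-yl]-3,5,5-trimethylcyclohex-3-en-1-yl acetate
Product: 13 {(2E)-5-[(4R)-4-(acetyloxy)-2,6,6-trimethylcyclohex-1-en-1-yl]-3-methylpent-2-en-4-yn-1-yl}triphenylphosphonium bromide
Conditions: PPh3·HBr, MeOH, rt; crystallisation
Reagents that add atoms: triphenylphosphonium bromide, [Br-].c1ccccc1[PH+](c1ccccc1)c1ccccc1
Why: Acid-promoted substitution of the primary allylic alcohol by triphenylphosphine should give the allylic phosphonium salt at C11, the secondary acetate being inert and the 9E salt being purified by crystallisation.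

Step 8
Reactants: 13 {(2E)-5-[(4R)-4-(acetyloxy)-2,6,6-trimethylcyclohex-1-en-1-yl]-3-methylpent-2-en-4-yn-1-yl}triphenylphosphonium bromide; 14 (2E,4E,6E)-2,7-dimethylocta-2,4,6-trienedial (3 equiv)
Product: 17 (2E,4E,6E,8E,10E)-13-[(4R)-4-hydroxy-2,6,6-trimethylcyclohex-1-en-1-yl]-2,7,11-trimethyltrideca-2,4,6,8,10-pentaen-12-ynal, via C15 ylide 15 (not isolated), via C25 acetoxy aldehyde 16 (not isolated)
Conditions: NaOMe (1.1 equiv), CH2Cl2/MeOH, 0 °C → rt; then NaOMe (0.5 equiv), rt; heptane, reflux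
Reagents that add atoms: none
Why: Wittig olefination with excess dialdehyde should form C11=C12 on one formyl group only, methoxide then removes the acetate by transesterification, and the hindered 11Z isomer should relax to 11E on heating.

Step 9
Reactants: 17 (2E,4E,6E,8E,10E)-13-[(4R)-4-hydroxy-2,6,6-trimethylcyclohex-1-en-1-yl]-2,7,11-trimethyltrideca-2,4,6,8,10-pentaen-12-ynal
Product: 18 (1R)-4-[(3E,5E,7E,9E,11E)-13-hydroxy-3,7,12-trimethyltrideca-3,5,7,9,11-pentaen-1-yn-1-yl]-3,5,5-trimethylcyclohex-3-en-1-ol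
Conditions: NaBH4, MeOH/CH2Cl2, 0 °C
Reagents that add atoms: none
Why: Borohydride should reduce the conjugated aldehyde in 1,2-fashion to the primary allylic alcohol without touching the polyenyne.

Step 10
Reactants: 18 (1R)-4-[(3E,5E,7E,9E,11E)-13-hydroxy-3,7,12-trimethyltrideca-3,5,7,9,11-pentaen-1-yn-1-yl]-3,5,5-trimethylcyclohex-3-en-1-ol
Product: 19 {(2E,4E,6E,8E,10E)-13-[(4R)-4-hydroxy-2,6,6-trimethylcyclohex-1-en-1-yl]-2,7,11-trimethyltrideca-2,4,6,8,10-pentaen-12-yn-1-yl}triphenylphosphonium bromide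
Conditions: PPh3·HBr, MeOH/CH2Cl2, rt, dark
Reagents that add atoms: triphenylphosphonium bromide, [Br-].c1ccccc1[PH+](c1ccccc1)c1ccccc1
Why: As for retinol-type polyenols, the primary allylic alcohol should be replaced by triphenylphosphine at the chain terminus C12', the homoallylic secondary C3 hydroxyl staying untouched.

Step 11
Reactants: 20 (R)-α-ionone; 21 diethyl (cyanomethyl)phosphonate
Product: 22 (2E,4E)-3-methyl-5-[(1R)-2,6,6-trimethylcyclohex-2-en-1-yl]penta-2,4-dienenitrile
Conditions: NaH, THF, 0 °C → rt; chromatography (9'E from 9'Z)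
Reagents that add atoms: none
Why: Horner–Wadsworth–Emmons olefination of the methyl ketone should give mainly the 9'E dienenitrile, the weakly basic stabilised anion leaving the C6' stereocentre untouched.

Step 12
Reactants: 22 (2E,4E)-3-methyl-5-[(1R)-2,6,6-trimethylcyclohex-2-en-1-yl]penta-2,4-dienenitrile
Product: 23 (2E,4E)-3-methyl-5-[(1R)-2,6,6-trimethyl-4-oxocyclohex-2-en-1-yl]penta-2,4-dienenitrile
Conditions: Rh2(C6H10NO)4 (dirhodium tetracaprolactamate, 1 mol %), t-BuOOH (70% aq.), 1,2-dichloroethane, 40 °C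
Reagents that add atoms: tert-butyl hydroperoxide, CC(C)(C)OO
Why: Radical allylic oxidation should take place at the ring methylene C3' next to C4'=C5' in preference to the hindered tertiary C6'–H, and the base-free conditions are chosen to keep the C6' configuration.

Step 13
Reactants: 23 (2E,4E)-3-methyl-5-[(1R)-2,6,6-trimethyl-4-oxocyclohex-2-en-1-yl]penta-2,4-dienenitrile
Product: 24 (2E,4E)-5-[(1R,4R)-4-hydroxy-2,6,6-trimethylcyclohex-2-en-1-yl]-3-methylpenta-2,4-dienenitrile
Conditions: LiBH(s-Bu)3, THF, −78 °C; H2O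
Reagents that add atoms: none
Why: The bulky hydride should reduce the β-methyl enone in 1,2-fashion from the face opposite the pseudoaxial C1' methyl group, which places the hydroxyl trans to the pseudoaxial C6' side chain (3'R).

Step 14
Reactants: 24 (2E,4E)-5-[(1R,4R)-4-hydroxy-2,6,6-trimethylcyclohex-2-en-1-yl]-3-methylpenta-2,4-dienenitrile
Product: 26 (2E,4E)-5-[(1R,4R)-4-hydroxy-2,6,6-trimethylcyclohex-2-en-1-yl]-3-methylpenta-2,4-dienal, via aldimine 25 (not isolated)
Conditions: i-Bu2AlH (3 equiv), CH2Cl2, −78 °C; aq. KNaC4H4O6 (potassium sodium tartrate), then wet SiO2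
Reagents that add atoms: water, O
Why: Partial reduction of the nitrile stops at the N-metallated imine, which should hydrolyse under near-neutral work-up to the dienal without harming the acid-sensitive allylic alcohol.

Step 15
Reactants: 19 {(2E,4E,6E,8E,10E)-13-[(4R)-4-hydroxy-2,6,6-trimethylcyclohex-1-en-1-yl]-2,7,11-trimethyltrideca-2,4,6,8,10-pentaen-12-yn-1-yl}triphenylphosphonium bromide; 26 (2E,4E)-5-[(1R,4R)-4-hydroxy-2,6,6-trimethylcyclohex-2-en-1-yl]-3-methylpenta-2,4-dienal
Product: 28 (3R,3'R,6'R)-7,8-didehydro-β,ε-carotene-3,3'-diol (monadoxanthin), via C25 ylide 27 (not isolated)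
Conditions: 1,2-epoxybutane, EtOH, reflux, Ar, dark; chromatography, crystallisation
Reagents that add atoms: none
Why: Wittig olefination under the near-neutral epoxide conditions should form C11'=C12' without protecting groups and without epimerising C6', and the warm medium should favour the unhindered all-E isomer.

Compound list
1 | N-methoxy-N-methyl-2-methylpropanamide | CC(C)C(=O)N(C)OC | starting material
2 | isopropenylmagnesium bromide | CC(=C)[Mg]Br | starting material
3 | bromomagnesium 3-[methoxy(methyl)amino]-2,4-dimethylpent-1-en-3-olate | CC(C)C(O[Mg]Br)(N(C)OC)C(C)=C | intermediate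
4 | 2,4-dimethylpent-1-en-3-one | CC(C)C(=O)C(C)=C | intermediate
5 | [(2,4-dimethylpenta-1,3-dien-3-yl)oxy]tri(propan-2-yl)silane | CC(C)[Si](C(C)C)(C(C)C)OC(C(C)=C)=C(C)C | intermediate
6 | but-3-en-2-one | CC(=O)C=C | starting material
7 | 1-[(1R)-3,5,5-trimethyl-4-{[tri(propan-2-yl)silyl]oxy}cyclohex-3-en-1-yl]ethan-1-one | CC(C)[Si](C(C)C)(C(C)C)OC1=C(C)C[C@@H](C(C)=O)CC1(C)C | intermediate
8 | cesium (4R)-4-acetyl-2,6,6-trimethylcyclohex-1-en-1-olate | [Cs+].[O-]C1=C(C)C[C@@H](C(C)=O)CC1(C)C | intermediate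
9 | (4R)-4-acetyl-2,6,6-trimethylcyclohex-1-en-1-yl trifluoromethanesulfonate | O=S(=O)(OC1=C(C)C[C@@H](C(C)=O)CC1(C)C)C(F)(F)F | intermediate
10 | (1R)-3,5,5-trimethyl-4-{[(trifluoromethyl)sulfonyl]oxy}cyclohex-3-en-1-yl acetate | O=S(=O)(OC1=C(C)C[C@@H](OC(C)=O)CC1(C)C)C(F)(F)F | intermediate
11 | (2E)-3-methylpent-2-en-4-yn-1-ol | C#C/C(C)=C/CO | starting material
12 | (1R)-4-[(3E)-5-hydroxy-3-methylpent-3-en-1-yn-1-yl]-3,5,5-trimethylcyclohex-3-en-1-yl acetate | OC/C=C(\C)C#CC1=C(C)C[C@@H](OC(C)=O)CC1(C)C | intermediate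
13 | {(2E)-5-[(4R)-4-(acetyloxy)-2,6,6-trimethylcyclohex-1-en-1-yl]-3-methylpent-2-en-4-yn-1-yl}triphenylphosphonium bromide | [Br-].c1ccccc1[P+](c1ccccc1)(c1ccccc1)C/C=C(\C)C#CC1=C(C)C[C@@H](OC(C)=O)CC1(C)C | intermediate
14 | (2E,4E,6E)-2,7-dimethylocta-2,4,6-trienedial | O=C/C(C)=C/C=C/C=C(C)/C=O | starting material
15 | {(2E)-5-[(4R)-4-(acetyloxy)-2,6,6-trimethylcyclohex-1-en-1-yl]-3-methylpent-2-en-4-yn-1-ylidene}triphenylphosphorane | c1ccccc1P(c1ccccc1)(c1ccccc1)=C/C=C(\C)C#CC1=C(C)C[C@@H](OC(C)=O)CC1(C)C | intermediate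
16 | (1R)-3,5,5-trimethyl-4-[(3E,5E,7E,9E,11E)-3,7,12-trimethyl-13-oxotrideca-3,5,7,9,11-pentaen-1-yn-1-yl]cyclohex-3-en-1-yl acetate | O=C/C(C)=C/C=C/C=C(C)/C=C/C=C(\C)C#CC1=C(C)C[C@@H](OC(C)=O)CC1(C)C | intermediate
17 | (2E,4E,6E,8E,10E)-13-[(4R)-4-hydroxy-2,6,6-trimethylcyclohex-1-en-1-yl]-2,7,11-trimethyltrideca-2,4,6,8,10-pentaen-12-ynal | O=C/C(C)=C/C=C/C=C(C)/C=C/C=C(\C)C#CC1=C(C)C[C@@H](O)CC1(C)C | intermediate
18 | (1R)-4-[(3E,5E,7E,9E,11E)-13-hydroxy-3,7,12-trimethyltrideca-3,5,7,9,11-pentaen-1-yn-1-yl]-3,5,5-trimethylcyclohex-3-en-1-ol | OC/C(C)=C/C=C/C=C(C)/C=C/C=C(\C)C#CC1=C(C)C[C@@H](O)CC1(C)C | intermediate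
19 | {(2E,4E,6E,8E,10E)-13-[(4R)-4-hydroxy-2,6,6-trimethylcyclohex-1-en-1-yl]-2,7,11-trimethyltrideca-2,4,6,8,10-pentaen-12-yn-1-yl}triphenylphosphonium bromide | [Br-].c1ccccc1[P+](c1ccccc1)(c1ccccc1)C/C(C)=C/C=C/C=C(C)/C=C/C=C(\C)C#CC1=C(C)C[C@@H](O)CC1(C)C | intermediate
20 | (R)-α-ionone, (3E)-4-[(1R)-2,6,6-trimethylcyclohex-2-en-1-yl]but-3-en-2-one | CC1=CCCC(C)(C)[C@H]1/C=C/C(C)=O | starting material
21 | diethyl (cyanomethyl)phosphonate | CCOP(=O)(CC#N)OCC | starting material
22 | (2E,4E)-3-methyl-5-[(1R)-2,6,6-trimethylcyclohex-2-en-1-yl]penta-2,4-dienenitrile | CC1=CCCC(C)(C)[C@H]1/C=C/C(C)=C/C#N | intermediate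
23 | (2E,4E)-3-methyl-5-[(1R)-2,6,6-trimethyl-4-oxocyclohex-2-en-1-yl]penta-2,4-dienenitrile | CC1=CC(=O)CC(C)(C)[C@H]1/C=C/C(C)=C/C#N | intermediate
24 | (2E,4E)-5-[(1R,4R)-4-hydroxy-2,6,6-trimethylcyclohex-2-en-1-yl]-3-methylpenta-2,4-dienenitrile | CC1=C[C@H](O)CC(C)(C)[C@H]1/C=C/C(C)=C/C#N | intermediate
25 | (2E,4E)-5-[(1R,4R)-4-hydroxy-2,6,6-trimethylcyclohex-2-en-1-yl]-3-methylpenta-2,4-dien-1-imine | CC1=C[C@H](O)CC(C)(C)[C@H]1/C=C/C(C)=C/C=N | intermediate
26 | (2E,4E)-5-[(1R,4R)-4-hydroxy-2,6,6-trimethylcyclohex-2-en-1-yl]-3-methylpenta-2,4-dienal | CC1=C[C@H](O)CC(C)(C)[C@H]1/C=C/C(C)=C/C=O | intermediate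
27 | {(2E,4E,6E,8E,10E)-13-[(4R)-4-hydroxy-2,6,6-trimethylcyclohex-1-en-1-yl]-2,7,11-trimethyltrideca-2,4,6,8,10-pentaen-12-yn-1-ylidene}triphenylphosphorane | c1ccccc1P(c1ccccc1)(c1ccccc1)=C/C(C)=C/C=C/C=C(C)/C=C/C=C(\C)C#CC1=C(C)C[C@@H](O)CC1(C)C | intermediate
28 | (3R,3'R,6'R)-7,8-didehydro-β,ε-carotene-3,3'-diol (monadoxanthin) | CC1=C[C@H](O)CC(C)(C)[C@H]1/C=C/C(C)=C/C=C/C(C)=C/C=C/C=C(C)/C=C/C=C(\C)C#CC1=C(C)C[C@@H](O)CC1(C)C | target

Total step count: 15. Longest linear sequence: 11 steps (steps 1–10, then step 15); steps 11–14 form the ε-end branch.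

Steps most likely to fail

Step 3. The hindered diene may lose its silyl group to adventitious acid, the addition may stop at an open-chain conjugate adduct, or the catalyst may discriminate the enone faces poorly. The fallback replaces catalyst control by auxiliary control; it sets out from 5 and comes back at 7. Diene 5 is combined with (4R)-3-acryloyl-4-benzyl-1,3-oxazolidin-2-one under Et2AlCl in CH2Cl2 at −78 °C; the chelated imide is shielded on one face by the benzyl group, so the same two bonds should form in one operation and give (4R)-4-benzyl-3-{[(1R)-3,5,5-trimethyl-4-{[tri(propan-2-yl)silyl]oxy}cyclohex-3-en-1-yl]carbonyl}-1,3-oxazolidin-2-one F1. Aminolysis with MeNH(OMe)·HCl and AlMe3 gives (1R)-N-methoxy-N,3,5,5-tetramethyl-4-{[tri(propan-2-yl)silyl]oxy}cyclohex-3-ene-1-carboxamide F2, and MeMgBr then gives 7.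

Step 4. The liberated enolate may exchange protons with the methyl ketone before it is triflated, which would move the enolate, erode C3 or start an aldol reaction. The fallback avoids an acidic carbonyl at this stage; it sets out from 5 and comes back at 9. Diene 5 and 2,2,2-trifluoroethyl acrylate, under the catalyst of step 3, should give 2,2,2-trifluoroethyl (1R)-3,5,5-trimethyl-4-{[tri(propan-2-yl)silyl]oxy}cyclohex-3-ene-1-carboxylate F3, whose ester α-proton is too weakly acidic to exchange. CsF and PhNTf2 give 2,2,2-trifluoroethyl (1R)-3,5,5-trimethyl-4-{[(trifluoromethyl)sulfonyl]oxy}cyclohex-3-ene-1-carboxylate F4. MeNH(OMe)·HCl with i-PrMgCl at −20 °C gives (1R)-N-methoxy-N,3,5,5-tetramethyl-4-{[(trifluoromethyl)sulfonyl]oxy}cyclohex-3-ene-1-carboxamide F5, and MeMgBr at −20 °C gives 9.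

Step 13. Hydride delivery may show poor facial selectivity, so that the cis alcohol forms in quantity. The fallback corrects the carbinol centre by inversion; it sets out from 23 and comes back at 24. Reduction of 23 with NaBH4 and CeCl3 in MeOH gives, beside 24, (2E,4E)-5-[(1R,4S)-4-hydroxy-2,6,6-trimethylcyclohex-2-en-1-yl]-3-methylpenta-2,4-dienenitrile F6, which is separated. Mitsunobu reaction of F6 with 4-nitrobenzoic acid, PPh3 and diisopropyl azodicarboxylate should invert C3' and give (1R,4R)-4-[(1E,3E)-4-cyano-3-methylbuta-1,3-dien-1-yl]-3,5,5-trimethylcyclohex-2-en-1-yl 4-nitrobenzoate F7; methanolysis with K2CO3 in MeOH gives 24.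

Further compounds
F1 | step 3 | (4R)-4-benzyl-3-{[(1R)-3,5,5-trimethyl-4-{[tri(propan-2-yl)silyl]oxy}cyclohex-3-en-1-yl]carbonyl}-1,3-oxazolidin-2-one | CC(C)[Si](C(C)C)(C(C)C)OC1=C(C)C[C@@H](C(=O)N2[C@H](Cc3ccccc3)COC2=O)CC1(C)C
F2 | step 3 | (1R)-N-methoxy-N,3,5,5-tetramethyl-4-{[tri(propan-2-yl)silyl]oxy}cyclohex-3-ene-1-carboxamide | CC(C)[Si](C(C)C)(C(C)C)OC1=C(C)C[C@@H](C(=O)N(C)OC)CC1(C)C
F3 | step 4 | 2,2,2-trifluoroethyl (1R)-3,5,5-trimethyl-4-{[tri(propan-2-yl)silyl]oxy}cyclohex-3-ene-1-carboxylate | CC(C)[Si](C(C)C)(C(C)C)OC1=C(C)C[C@@H](C(=O)OCC(F)(F)F)CC1(C)C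
F4 | step 4 | 2,2,2-trifluoroethyl (1R)-3,5,5-trimethyl-4-{[(trifluoromethyl)sulfonyl]oxy}cyclohex-3-ene-1-carboxylate | O=S(=O)(OC1=C(C)C[C@@H](C(=O)OCC(F)(F)F)CC1(C)C)C(F)(F)F
F5 | step 4 | (1R)-N-methoxy-N,3,5,5-tetramethyl-4-{[(trifluoromethyl)sulfonyl]oxy}cyclohex-3-ene-1-carboxamide | O=S(=O)(OC1=C(C)C[C@@H](C(=O)N(C)OC)CC1(C)C)C(F)(F)F
F6 | step 13 | (2E,4E)-5-[(1R,4S)-4-hydroxy-2,6,6-trimethylcyclohex-2-en-1-yl]-3-methylpenta-2,4-dienenitrile | CC1=C[C@@H](O)CC(C)(C)[C@H]1/C=C/C(C)=C/C#N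
F7 | step 13 | (1R,4R)-4-[(1E,3E)-4-cyano-3-methylbuta-1,3-dien-1-yl]-3,5,5-trimethylcyclohex-2-en-1-yl 4-nitrobenzoate | CC1=C[C@H](OC(=O)c2ccc(cc2)[N+](=O)[O-])CC(C)(C)[C@H]1/C=C/C(C)=C/C#N
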